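## Analysis of the target

Rubioncolin C (22) consists of two naphthalene units joined through one oxygen. One is a naphthoate (ring A fully substituted, ring B its benzo ring) and the other a 1,4-naphthoquinone (ring C the quinone ring, ring D its benzo ring). Ring A carries in sequence a free hydroxyl at C1, the methyl ester at C2, the prenyl group at C3 and the ether oxygen at C4, which is bonded to C2' of ring C. There is no stereocentre, and the only double bond outside the rings ends in two methyl groups, so no configuration has to be set. Three groups are sensitive: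
- the 2-aryloxyquinone is a vinylogous ester and gives up its aryloxy group to nucleophiles by addition–elimination;
- the prenyl alkene sits between an ester carbonyl and the ether oxygen and is open to acid-promoted addition;
- ring A is a hydroquinone mono-ether and is open to oxidants.

The difficulty is that ring A is a tetrasubstituted hydroquinone whose two oxygens must end up different (O1 free, O4 arylated). O4 is shielded by the prenyl group and the peri hydrogen at C5, and a free ring A hydroquinone would exchange electrons with any quinone electrophile offered to it. The strategy rests on the array C1(OH)–C2–C3–C4(OAr) fused to the unsubstituted ring B. This is the pattern a chromium carbene benzannulation delivers: C4 with its oxygen from the carbene carbon, C1 with its hydroxyl from a carbonyl ligand, C2 and C3 from an alkyne, and C4a to C8a from a phenyl group.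

## Retrosynthetic reasoning

**22 from 20.** No skeletal bond is cut. The two carbonyl groups of ring C are traced back to the methoxymethyl ethers of 20, because the aryloxyquinone would not survive the organometallic, oxidative and basic steps before it. The forward reaction has to cleave two acetals without touching the prenyl group, then oxidise the hydroquinone 21 while leaving ring A alone.

**20 from 17, through 19 and 18.** The ester is traced back to the diethyl acetal of 17. The oxidation level is raised only after ring A exists, because the key step needs a bulky, electronically neutral group on the alkyne, whereas an ester would make the alkyne electron-poor and blur the steric bias. Going forward, the acetal has to be hydrolysed beside two aryl acetals, a hindered aldehyde oxidised in the presence of a free naphthol and a prenyl group, and the acid methylated without touching the phenol.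

**17 from 11 and 15.** Three bonds of ring A are cut at once: C3–C4, C1–C2 and C1–C8a. Ring A falls apart into the carbene carbon of 11 (C4, already bonded to the oxygen that carries ring C), one carbonyl ligand (C1 and O1), the alkyne carbons of 15 (C2 and C3) and the phenyl group of 11 (ring B). The cut is made here because the two oxygens then differ by origin, and the crowded C4–O bond is inherited from the carbene instead of being made by substitution on a finished ring. The forward reaction must insert the alkyne in one orientation, with the acetal carbon bonded to C1.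

**11 from 9 and 5.** The bond between the carbene carbon and the aryl oxygen is cut. It is formed at a planar, electrophilic carbene carbon, in the acyloxy complex 10 made from acylate 9, where the one ortho substituent of naphthol 5 matters little. Acylate 9 goes back to 6 and 7 by the addition of the aryl anion to a carbonyl ligand.

**5 from 2 and 1.** The C2–O bond of the ring C precursor is cut. The acetal oxygens of 2 direct lithiation to C2, and C2 and C3 are equivalent by symmetry, so one hydroxylation product is possible. Compound 2 is the bis-ether of the commercial diol 1.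

**15 from 12 and 13.** The bond between the propargylic and the allylic carbon is cut, which leads to two commercial C3 and C5 pieces. The forward reaction has to couple at the primary end of the allylic bromide.

## Alternatives that were turned down

**Alternative 1:** Aryne cycloaddition to a silyloxyfuran. Ring A is cut at C1–C8a and C4–C4a. The furan is methyl 4-(3-methylbut-2-en-1-yl)-2-[(triisopropylsilyl)oxy]furan-3-carboxylate A1, and the aryne is released by fluoride from 2-(trimethylsilyl)phenyl trifluoromethanesulfonate A2. The aryne adds across C2 and C5 of A1. The oxygen bridge opens towards the silyloxy-stabilised cation and the ring aromatises to methyl 4-hydroxy-3-(3-methylbut-2-en-1-yl)-1-[(triisopropylsilyl)oxy]-2-naphthoate A3, with O1 silylated and O4 free. The ether would then be made from A3 and 2-bromonaphthalene-1,4-dione A4, followed by desilylation.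
- For: it is shorter than the chosen route, needs no stoichiometric chromium and carries the ester at the right oxidation level from the start. On step economy and on the ester it is the stronger plan.
- Against: A1 is the silyl ketene acetal of a butenolide, and the fluoride that releases the aryne can also strip its silyl group. The bond hardest to make is postponed: the hindered O4–H of A3 has to displace bromide from A4, which is also an oxidant towards the electron-rich naphthol.
- Comparison: the chosen strategy pays with more steps but forms that C–O bond before ring A exists.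

**Alternative 2:** Ring C from a squarate. The disconnection removes ring C from a finished ether. Methyl 1-hydroxy-4-[(4-hydroxy-3-oxo-4-phenylcyclobut-1-en-1-yl)oxy]-3-(3-methylbut-2-en-1-yl)naphthalene-2-carboxylate A5 is heated. The four-membered ring opens to a vinylketene, whose ketene carbon closes onto the ortho carbon of the phenyl group (C4'–C4a'). Tautomerisation gives methyl 4-[(1,4-dihydroxynaphthalen-2-yl)oxy]-1-hydroxy-3-(3-methylbut-2-en-1-yl)-2-naphthoate A6, which is the same hydroquinone as 21 and is one air oxidation from 22.
- For: the key step is neutral and reagent-free, ring C needs no protecting groups, and no acid comes near the prenyl group. That endgame is better than the chosen one.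
- Against: A5 still requires a ring A naphthol of the A3 type with its oxygens already differentiated, so ring A must be made by another route first. The naphthol must be attached to a squarate by substitution at the hindered O4. The phenyl nucleophile must then pick one of two ring carbonyls beside an ester and a phenol.
- Comparison: it solves ring C but leaves the ring A problem open and is longer overall. The chosen strategy solves the oxygen differentiation and the ether in one step.

**Alternative 3:** Ring expansion of an indanedione. Ring A is cut at C1–C2. Methoxide opens methyl 2-[2-(3-methylbut-2-en-1-yl)-1,3-dioxo-2,3-dihydro-1H-inden-2-yl]acetate A7 by retro-Claisen cleavage to racemic methyl 2-[4-methoxy-2-(3-methylbut-2-en-1-yl)-4-oxobutanoyl]benzoate A8. Its ester enolate closes on the benzoate to give methyl 1,4-dihydroxy-3-(3-methylbut-2-en-1-yl)-2-naphthoate A9.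
- For: this is the shortest and cheapest entry to ring A, free of metals and with the ester in place. On step economy it beats the chosen route clearly.
- Against: A9 is a free, air-sensitive hydroquinone whose hydroxyls differ only through the hydrogen bond of O1–H to the ester. Its hindered O4–H would have to attack A4, and hydroquinone and quinone exchange electrons faster than they are likely to couple.
- Comparison: the chosen strategy is longer, but the difference between O1 and O4 follows from the mechanism, and a free ring A hydroquinone never meets a quinone.

Key step: step 6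

Remark: naphthalene-1,4-diol (1) is taken as the purchased starting material in place of its quinone, which saves a reduction.

## Route

Step 1
Reactants: 1 naphthalene-1,4-diol
Product: 2 1,4-bis(methoxymethoxy)naphthalene
Conditions: NaH, MOMCl, DMF, 0 °C to rt, Ar
Reagents that add atoms: chloromethyl methyl ether, COCCl
Why: Williamson-type O-alkylation of the bis-phenoxide; the methoxymethyl ethers direct the lithiation of step 2, survive every step up to step 9 and leave under mild acid.

Step 2
Reactants: 2 1,4-bis(methoxymethoxy)naphthalene
Product: 5 1,4-bis(methoxymethoxy)naphthalen-2-ol, via 2-lithio arene 3 (not isolated), via dimethyl arylboronate 4 (not isolated)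
Conditions: n-BuLi, THF, 0 °C to rt; B(OMe)3, −78 °C to rt; AcOH, 30% H2O2, 0 °C
Reagents that add atoms: hydrogen peroxide, OO
Why: Directed ortho-metalation by the acetal oxygens (C2 and C3 are equivalent, so one product), borylation, and oxidation of the boronate with 1,2-shift of the aryl group from boron to oxygen should give the naphthol.

Step 3
Reactants: 6 chromium hexacarbonyl; 7 phenyllithium
Product: 9 tetramethylammonium pentacarbonyl[oxido(phenyl)methylidene]chromate, via lithium acylchromate 8 (not isolated)
Conditions: Et2O, 0 °C to rt; then Me4NBr, H2O
Reagents that add atoms: tetramethylammonium bromide, C[N+](C)(C)C.[Br-]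
Why: Fischer's carbene synthesis: the aryl anion adds to a carbonyl ligand, and cation exchange gives the storable ammonium acylate.

Step 4
Reactants: 9 tetramethylammonium pentacarbonyl[oxido(phenyl)methylidene]chromate; 5 1,4-bis(methoxymethoxy)naphthalen-2-ol
Product: 11 pentacarbonyl{[1,4-bis(methoxymethoxy)naphthalen-2-yl]oxy(phenyl)methylidene}chromium, via acetoxy(phenyl)carbene complex 10 (not isolated)
Conditions: AcBr (1.0 equiv), CH2Cl2, −40 °C; then 5, −40 to 0 °C, Ar
Reagents that add atoms: none
Why: O-acylation turns the acylate into an acyloxycarbene whose carbene carbon behaves like an anhydride carbonyl; the naphthol adds there and acetate leaves (addition–elimination), the established way to aryloxycarbene complexes of zerovalent chromium.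

Step 5
Reactants: 12 3,3-diethoxyprop-1-yne; 13 1-bromo-3-methylbut-2-ene
Product: 15 1,1-diethoxy-6-methylhept-5-en-2-yne, via alkynylmagnesium bromide 14 (not isolated)
Conditions: EtMgBr, THF, 0 °C to rt; CuBr·SMe2 (5 mol %), 13, 0 °C to rt
Reagents that add atoms: none
Why: Copper-catalysed allylic substitution of the alkynyl Grignard reagent at the primary carbon of the allylic bromide should give the skipped enyne; no base strong enough to isomerise it is present.

Step 6
Reactants: 11 pentacarbonyl{[1,4-bis(methoxymethoxy)naphthalen-2-yl]oxy(phenyl)methylidene}chromium; 15 1,1-diethoxy-6-methylhept-5-en-2-yne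
Product: 17 4-{[1,4-bis(methoxymethoxy)naphthalen-2-yl]oxy}-2-(diethoxymethyl)-3-(3-methylbut-2-en-1-yl)naphthalen-1-ol, via tricarbonylchromium naphthol complex 16 (not isolated)
Conditions: 15 (1.5 equiv), THF, 55 °C, Ar; then air, light, rt; NEt3-washed SiO2
Reagents that add atoms: none
Why: Dötz benzannulation: thermal loss of one carbonyl ligand from 11 lets the alkyne coordinate and insert into the Cr=C bond (bond C3–C4) to a vinylcarbene, a carbonyl ligand inserts (bond C1–C2) to a chromium-bound vinylketene, and this closes onto the ortho carbon of the phenyl group (bond C1–C8a). Ring A is thus closed by a thermal 6π-electrocyclisation of the dienylketene, and tautomerisation of the cyclohexadienone gives the naphthol, held at first as complex 16 and released by air and light. The closest known reaction type is the benzannulation of aryloxy-substituted chromium carbene complexes with alkynes, used to make diaryl ethers. No stereocentre is formed. The step needs one orientation of alkyne insertion: in the vinylcarbene the central position lies against a carbonyl ligand and should take the unbranched CH2 of the prenyl arm, so that the α-branched acetal carbon sits on the new carbene carbon, which picks up the carbonyl ligand and becomes C2 next to C1. It also needs carbonyl insertion to win over indene or cyclobutenone formation, which chromium, an ethereal solvent, moderate temperature and an excess of alkyne favour. The carbene oxygen arrives on C4 already bearing ring C, and the carbonyl oxygen appears as the free C1 hydroxyl, so the two oxygens of ring A are differentiated by their origin. The acetal, the aryl acetals and the trisubstituted alkene are spectators under these neutral conditions.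

Step 7
Reactants: 17 4-{[1,4-bis(methoxymethoxy)naphthalen-2-yl]oxy}-2-(diethoxymethyl)-3-(3-methylbut-2-en-1-yl)naphthalen-1-ol
Product: 18 4-{[1,4-bis(methoxymethoxy)naphthalen-2-yl]oxy}-1-hydroxy-3-(3-methylbut-2-en-1-yl)naphthalene-2-carbaldehyde
Conditions: PPTS (cat.), acetone/H2O, rt
Reagents that add atoms: water, O
Why: Acetal hydrolysis; the ortho hydroxyl assists ionisation of the benzylic acetal, so buffered acid that leaves aryl methoxymethyl ethers intact should suffice, and the hydrogen-bonded hydroxy aldehyde is far less air-sensitive than 17.

Step 8
Reactants: 18 4-{[1,4-bis(methoxymethoxy)naphthalen-2-yl]oxy}-1-hydroxy-3-(3-methylbut-2-en-1-yl)naphthalene-2-carbaldehyde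
Product: 19 4-{[1,4-bis(methoxymethoxy)naphthalen-2-yl]oxy}-1-hydroxy-3-(3-methylbut-2-en-1-yl)naphthalene-2-carboxylic acid
Conditions: NaClO2, NaH2PO4, 2-methyl-2-butene (large excess), t-BuOH/THF/H2O, 0 °C to rt
Reagents that add atoms: sodium chlorite, [Na+].[O-]Cl=O
Why: Pinnick oxidation: chlorous acid adds to the aldehyde and fragments to the acid, a process little affected by the two ortho substituents; the excess alkene scavenges hypochlorous acid and so protects the prenyl group and the electron-rich rings.

Step 9
Reactants: 19 4-{[1,4-bis(methoxymethoxy)naphthalen-2-yl]oxy}-1-hydroxy-3-(3-methylbut-2-en-1-yl)naphthalene-2-carboxylic acid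
Product: 20 methyl 4-{[1,4-bis(methoxymethoxy)naphthalen-2-yl]oxy}-1-hydroxy-3-(3-methylbut-2-en-1-yl)naphthalene-2-carboxylate
Conditions: MeI, KHCO3, DMF, rt
Reagents that add atoms: iodomethane, CI
Why: SN2 O-alkylation of the carboxylate; KHCO3 is too weak to ionise the hydrogen-bonded phenol, and attack at the methyl carbon is indifferent to the hindrance that would block a Fischer esterification.

Step 10
Reactants: 20 methyl 4-{[1,4-bis(methoxymethoxy)naphthalen-2-yl]oxy}-1-hydroxy-3-(3-methylbut-2-en-1-yl)naphthalene-2-carboxylate
Product: 22 rubioncolin C, via hydroquinone 21 (not isolated)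
Conditions: HCl (3 M in MeOH), THF, rt, Ar; evaporation; then Ag2O, MgSO4, Et2O, rt
Reagents that add atoms: none
Why: Acid-catalysed transacetalisation moves both methoxymethyl groups to methanol, and Ag2O then oxidises the free 1,4-diol of ring C to the quinone. Ring A should stay untouched because its oxidation would require loss of the aryl ether and its phenol is tied to the ester by a hydrogen bond. Oxygen is excluded until the acid is removed, so the aryloxyquinone never meets acidic methanol.

## Compound list

1 | naphthalene-1,4-diol | Oc1ccc(O)c2ccccc12 | starting material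
2 | 1,4-bis(methoxymethoxy)naphthalene | COCOc1ccc(OCOC)c2ccccc12 | intermediate
3 | [1,4-bis(methoxymethoxy)naphthalen-2-yl]lithium | [Li]c1cc(OCOC)c2ccccc2c1OCOC | intermediate (not isolated)
4 | dimethyl [1,4-bis(methoxymethoxy)naphthalen-2-yl]boronate | COB(OC)c1cc(OCOC)c2ccccc2c1OCOC | intermediate (not isolated)
5 | 1,4-bis(methoxymethoxy)naphthalen-2-ol | Oc1cc(OCOC)c2ccccc2c1OCOC | intermediate
6 | chromium hexacarbonyl | O=C=[Cr](=C=O)(=C=O)(=C=O)(=C=O)=C=O | starting material
7 | phenyllithium | [Li]c1ccccc1 | starting material
8 | lithium pentacarbonyl[oxido(phenyl)methylidene]chromate | [Li+].[O-]C(c1ccccc1)=[Cr](=C=O)(=C=O)(=C=O)(=C=O)=C=O | intermediate (not isolated)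
9 | tetramethylammonium pentacarbonyl[oxido(phenyl)methylidene]chromate | C[N+](C)(C)C.[O-]C(c1ccccc1)=[Cr](=C=O)(=C=O)(=C=O)(=C=O)=C=O | intermediate
10 | pentacarbonyl[acetoxy(phenyl)methylidene]chromium | CC(=O)OC(c1ccccc1)=[Cr](=C=O)(=C=O)(=C=O)(=C=O)=C=O | intermediate (not isolated)
11 | pentacarbonyl{[1,4-bis(methoxymethoxy)naphthalen-2-yl]oxy(phenyl)methylidene}chromium | O=C=[Cr](=C=O)(=C=O)(=C=O)(=C=O)=C(Oc1cc(OCOC)c2ccccc2c1OCOC)c1ccccc1 | intermediate
12 | 3,3-diethoxyprop-1-yne | CCOC(OCC)C#C | starting material
13 | 1-bromo-3-methylbut-2-ene | CC(C)=CCBr | starting material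
14 | (3,3-diethoxyprop-1-yn-1-yl)magnesium bromide | CCOC(OCC)C#C[Mg]Br | intermediate (not isolated)
15 | 1,1-diethoxy-6-methylhept-5-en-2-yne | CCOC(OCC)C#CCC=C(C)C | intermediate
16 | tricarbonylchromium complex of 17, the metal η6-bound to the newly formed ring A | CCOC(OCC)c1c(CC=C(C)C)c(Oc2cc(OCOC)c3ccccc3c2OCOC)c2ccccc2c1O.[Cr](=C=O)(=C=O)=C=O | intermediate (not isolated)
17 | 4-{[1,4-bis(methoxymethoxy)naphthalen-2-yl]oxy}-2-(diethoxymethyl)-3-(3-methylbut-2-en-1-yl)naphthalen-1-ol | CCOC(OCC)c1c(CC=C(C)C)c(Oc2cc(OCOC)c3ccccc3c2OCOC)c2ccccc2c1O | intermediate
18 | 4-{[1,4-bis(methoxymethoxy)naphthalen-2-yl]oxy}-1-hydroxy-3-(3-methylbut-2-en-1-yl)naphthalene-2-carbaldehyde | O=Cc1c(CC=C(C)C)c(Oc2cc(OCOC)c3ccccc3c2OCOC)c2ccccc2c1O | intermediate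
19 | 4-{[1,4-bis(methoxymethoxy)naphthalen-2-yl]oxy}-1-hydroxy-3-(3-methylbut-2-en-1-yl)naphthalene-2-carboxylic acid | OC(=O)c1c(CC=C(C)C)c(Oc2cc(OCOC)c3ccccc3c2OCOC)c2ccccc2c1O | intermediate
20 | methyl 4-{[1,4-bis(methoxymethoxy)naphthalen-2-yl]oxy}-1-hydroxy-3-(3-methylbut-2-en-1-yl)naphthalene-2-carboxylate | COC(=O)c1c(CC=C(C)C)c(Oc2cc(OCOC)c3ccccc3c2OCOC)c2ccccc2c1O | intermediate
21 | methyl 4-[(1,4-dihydroxynaphthalen-2-yl)oxy]-1-hydroxy-3-(3-methylbut-2-en-1-yl)naphthalene-2-carboxylate | COC(=O)c1c(CC=C(C)C)c(Oc2cc(O)c3ccccc3c2O)c2ccccc2c1O | intermediate (not isolated)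
22 | rubioncolin C, methyl 4-[(1,4-dioxo-1,4-dihydronaphthalen-2-yl)oxy]-1-hydroxy-3-(3-methylbut-2-en-1-yl)naphthalene-2-carboxylate | COC(=O)c1c(CC=C(C)C)c(OC2=CC(=O)c3ccccc3C2=O)c2ccccc2c1O | target

## Step count and least certain steps

Total step count: 10. Longest linear sequence: 8 steps (steps 1, 2, 4, 6, 7, 8, 9 and 10, from 1 to 22).

**Step 6 (key step).** The most likely failure is insertion of the alkyne in both orientations, because the two alkyne substituents differ only as a branched and an unbranched carbon. That would give a mixture of products with the C2 and C3 substituents exchanged. Loss of material through carbonyl-free cyclisation to indenes, or through thermal decay of the aryloxycarbene before it takes up the alkyne, is the second concern.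

Fallback: the regiochemistry is handed to silicon and the C2 carbon is added afterwards. Ethynyltrimethylsilane F1 is coupled with 13 as in step 5 to give trimethyl(5-methylhex-4-en-1-yn-1-yl)silane F2. Benzannulation of 11 with F2 under the conditions of step 6 should place the silyl group, which ends on the ketene carbon of the intermediate, next to C1. This gives 4-{[1,4-bis(methoxymethoxy)naphthalen-2-yl]oxy}-3-(3-methylbut-2-en-1-yl)-2-(trimethylsilyl)naphthalen-1-ol F3; the trimethylsilyl group is kept small so that the silylketene still cyclises. Ipso-protodesilylation ortho to the hydroxyl (TBAF, AcOH, THF, 40 °C) gives 4-{[1,4-bis(methoxymethoxy)naphthalen-2-yl]oxy}-3-(3-methylbut-2-en-1-yl)naphthalen-1-ol F4, handled under argon. Ortho-formylation of the phenol (MgCl2, NEt3, paraformaldehyde, MeCN, reflux) can only occur at C2 and rejoins the route at 18.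

**Step 4.** The naphthol may attack the acetyl carbonyl of 10 instead of the carbene carbon, which would acetylate 5 and return the acylate. The acyloxy- and aryloxycarbene complexes may also decompose during exchange and isolation.

Fallback: a one-flask sequence that no longer isolates 11. From 9, pivaloyl chloride (CH2Cl2, −40 °C) gives pentacarbonyl[(2,2-dimethylpropanoyloxy)(phenyl)methylidene]chromium F5, whose tert-butyl group closes the acyl-transfer channel. The nucleophile is the pre-formed sodium 1,4-bis(methoxymethoxy)naphthalen-2-olate F6 (from 5 and NaH in THF). After exchange the solvent is changed to THF, 15 is added and the mixture is warmed as in step 6, so that the route is rejoined at 17.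

**Step 8.** Chlorine dioxide or hypochlorous acid formed from the chlorite may oxidise the free ring A naphthol, a hydroquinone mono-ether, with loss of the aryl ether, or chlorinate ring C or the prenyl double bond.

Fallback: the phenol is masked before the oxidation. From 18, acetylation (Ac2O, pyridine, DMAP) gives 4-{[1,4-bis(methoxymethoxy)naphthalen-2-yl]oxy}-2-formyl-3-(3-methylbut-2-en-1-yl)naphthalen-1-yl acetate F7. Its chlorite oxidation under the conditions of step 8 gives 1-acetoxy-4-{[1,4-bis(methoxymethoxy)naphthalen-2-yl]oxy}-3-(3-methylbut-2-en-1-yl)naphthalene-2-carboxylic acid F8. Methanolysis of the aryl acetate (K2CO3, MeOH, rt) rejoins the route at 19.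

**Step 10.** Acid may add across the prenyl double bond, with the neighbouring ester carbonyl closing a lactone. If oxidation sets in before the acid is gone, the aryloxy group of the quinone may be exchanged for methoxide.

Fallback: acidolysis is replaced by a silyl transfer under basic conditions. From 20, TMSOTf and 2,2'-bipyridyl (CH2Cl2, 0 °C) convert the aryl methoxymethyl ethers, and the free phenol, into silyl ethers. This gives methyl 4-{[1,4-bis(trimethylsilyloxy)naphthalen-2-yl]oxy}-3-(3-methylbut-2-en-1-yl)-1-(trimethylsilyloxy)naphthalene-2-carboxylate F9. Water hydrolyses F9 to 21, where the route is rejoined before the Ag2O oxidation to 22.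

## Further compounds

F1 | step 6 | ethynyltrimethylsilane | C[Si](C)(C)C#C
F2 | step 6 | trimethyl(5-methylhex-4-en-1-yn-1-yl)silane | C[Si](C)(C)C#CCC=C(C)C
F3 | step 6 | 4-{[1,4-bis(methoxymethoxy)naphthalen-2-yl]oxy}-3-(3-methylbut-2-en-1-yl)-2-(trimethylsilyl)naphthalen-1-ol | C[Si](C)(C)c1c(CC=C(C)C)c(Oc2cc(OCOC)c3ccccc3c2OCOC)c2ccccc2c1O
F4 | step 6 | 4-{[1,4-bis(methoxymethoxy)naphthalen-2-yl]oxy}-3-(3-methylbut-2-en-1-yl)naphthalen-1-ol | Oc1cc(CC=C(C)C)c(Oc2cc(OCOC)c3ccccc3c2OCOC)c2ccccc12
F5 | step 4 | pentacarbonyl[(2,2-dimethylpropanoyloxy)(phenyl)methylidene]chromium | CC(C)(C)C(=O)OC(c1ccccc1)=[Cr](=C=O)(=C=O)(=C=O)(=C=O)=C=O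
F6 | step 4 | sodium 1,4-bis(methoxymethoxy)naphthalen-2-olate | [Na+].[O-]c1cc(OCOC)c2ccccc2c1OCOC
F7 | step 8 | 4-{[1,4-bis(methoxymethoxy)naphthalen-2-yl]oxy}-2-formyl-3-(3-methylbut-2-en-1-yl)naphthalen-1-yl acetate | CC(=O)Oc1c(C=O)c(CC=C(C)C)c(Oc2cc(OCOC)c3ccccc3c2OCOC)c2ccccc12
F8 | step 8 | 1-acetoxy-4-{[1,4-bis(methoxymethoxy)naphthalen-2-yl]oxy}-3-(3-methylbut-2-en-1-yl)naphthalene-2-carboxylic acid | CC(=O)Oc1c(C(=O)O)c(CC=C(C)C)c(Oc2cc(OCOC)c3ccccc3c2OCOC)c2ccccc12
F9 | step 10 | methyl 4-{[1,4-bis(trimethylsilyloxy)naphthalen-2-yl]oxy}-3-(3-methylbut-2-en-1-yl)-1-(trimethylsilyloxy)naphthalene-2-carboxylate | COC(=O)c1c(CC=C(C)C)c(Oc2cc(O[Si](C)(C)C)c3ccccc3c2O[Si](C)(C)C)c2ccccc2c1O[Si](C)(C)C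
A1 | alternative 1 | methyl 4-(3-methylbut-2-en-1-yl)-2-[(triisopropylsilyl)oxy]furan-3-carboxylate | COC(=O)c1c(CC=C(C)C)coc1O[Si](C(C)C)(C(C)C)C(C)C
A2 | alternative 1 | 2-(trimethylsilyl)phenyl trifluoromethanesulfonate | C[Si](C)(C)c1ccccc1OS(=O)(=O)C(F)(F)F
A3 | alternative 1 | methyl 4-hydroxy-3-(3-methylbut-2-en-1-yl)-1-[(triisopropylsilyl)oxy]-2-naphthoate | COC(=O)c1c(CC=C(C)C)c(O)c2ccccc2c1O[Si](C(C)C)(C(C)C)C(C)C
A4 | alternative 1 | 2-bromonaphthalene-1,4-dione | O=C1C=C(Br)C(=O)c2ccccc12
A5 | alternative 2 | methyl 1-hydroxy-4-[(4-hydroxy-3-oxo-4-phenylcyclobut-1-en-1-yl)oxy]-3-(3-methylbut-2-en-1-yl)naphthalene-2-carboxylate (racemic) | COC(=O)c1c(CC=C(C)C)c(OC2=CC(=O)C2(O)c2ccccc2)c2ccccc2c1O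
A6 | alternative 2 | methyl 4-[(1,4-dihydroxynaphthalen-2-yl)oxy]-1-hydroxy-3-(3-methylbut-2-en-1-yl)-2-naphthoate | COC(=O)c1c(CC=C(C)C)c(Oc2cc(O)c3ccccc3c2O)c2ccccc2c1O
A7 | alternative 3 | methyl 2-[2-(3-methylbut-2-en-1-yl)-1,3-dioxo-2,3-dihydro-1H-inden-2-yl]acetate | COC(=O)CC1(CC=C(C)C)C(=O)c2ccccc2C1=O
A8 | alternative 3 | methyl 2-[4-methoxy-2-(3-methylbut-2-en-1-yl)-4-oxobutanoyl]benzoate (racemic) | COC(=O)CC(CC=C(C)C)C(=O)c1ccccc1C(=O)OC
A9 | alternative 3 | methyl 1,4-dihydroxy-3-(3-methylbut-2-en-1-yl)-2-naphthoate | COC(=O)c1c(CC=C(C)C)c(O)c2ccccc2c1O
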